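(The rate constants are assumed, and the outcome is calculated.)

If substrate stands at a fraction s of the charge, target meets the side step as a pseudo-first-order loss with constant κs, where κ, the side constant at full charge, is 2.5 × 10⁻⁵ M⁻¹ s⁻¹ times 0.10 M, or 0.216 d⁻¹.

    2 substrate → target (k1 = 0.0021 M⁻¹ s⁻¹)
    2 substrate → homo dimer (k2 = 1.9 × 10⁻⁷ M⁻¹ s⁻¹)
    substrate + target → side product (k3 = 2.5 × 10⁻⁵ M⁻¹ s⁻¹)

| flask | substrate | remark | time |
|---|---|---|---|
| larch | 0.10 M | one stirred flow tank at steady state, fed with the mixture as stated, mean residence time 7.50 d |  |
| birch | 0.10 M | a single well-mixed tank run continuously and read at steady state, 2.5 d in it on average |  |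
| elm | 0.10 M | a closed flask charged with all of it at once and left for 2.5 d | 2.5 d |

- the set-up with the highest share of target in all that became target or side product, at the outlet or at the end ("none" if the first two lie within 2 percentage points) (larch / birch / elm / none)
- share of target in all that became target or side product, at the outlet or at the end, larch
- share of target in all that became target or side product, at the outlet or at the end, birch
- share of target in all that became target or side product, at the outlet or at the end, elm

- percentages count the substrate that a species holds: one target or homo dimer counts as two
- percentages count the substrate that a species holds: one side product counts as three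
- a step written with two of one species runs at k times the square of its concentration and takes two of it each time
- the stated concentrations are those of everything mixed, before any reaction; amounts are the same in each set-up
- run time (elm): 2.5 d

At steady state a tank delivers side product as fast as it forms, so the side product per target at the outlet is N = κsτ for mean residence time τ. Side product holds 3 substrate and target 2, so the share asked is 2/(2+3N).

The constant of the target step, 0.0021 M⁻¹ s⁻¹, stands far above the homo dimer step's 1.9 × 10⁻⁷ M⁻¹ s⁻¹ and the side step's 2.5 × 10⁻⁵ M⁻¹ s⁻¹. The reckoning here therefore takes the substrate balance as one minus s equal to Ds², with D = 2·0.0021 M⁻¹ s⁻¹·0.10 M·τ. In larch D is 272, which gives s of 0.0588, and in birch D is 90.7, which gives s of 0.0996. In elm, s falls as one over one plus D, and integration gives N = (κ/(2·0.0021 M⁻¹ s⁻¹·0.10 M))·[(one plus one over D)·ln(one plus D) minus one]. The values of N are 0.0953, 0.0538 and 0.0212. In powers of ten: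

| set-up | exponent of D | exponent of s | exponent of κτ | exponent of N |
|---|---|---|---|---|
| larch | 2.43 | −1.23 | 0.210 | −1.02 |
| birch | 1.96 | −1.00 | −0.268 | −1.27 |
| elm | 1.96 | −1.96 | −0.268 | −1.67 |

Reading from birch to larch, κτ gains 0.477 in the exponent, and s gives back about half of that, so N rises. The elm row lists s at the end of the run, while side product gathers along the whole run, so in that row the exponents of s and κτ do not add up to that of N. Elm shares birch's D and κτ, yet its N is lower: N divided by κτ gives elm a target-weighted mean s of 0.0393 over the run, lower than birch's steady 0.0996. The shares reckoned are 87.5% for larch, 92.5% for birch and 96.9% for elm, so elm leads birch by 4.4 percentage points, beyond the margin.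

The forecast gives 87.7%, 92.6% and 97% and names elm, saying that “the side reaction is second order across both”.

The best set-up is elm, with larch at 87.7%, birch at 92.6% and elm at 97.0%. At the larch outlet, substrate reads 5.76% of the charge, and κ with that reading and 7.50 d gives N of 0.0933, a share of 87.7%. In birch, substrate reads 9.84% of the charge, and κ with 2.5 d on average in the tank gives N of 0.0531, a share of 92.6%. The birch outlet holds 83.5% of the charge as target and 6.66% as side product.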